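**Plan**

1. Numbering: chromene O1, C2–C4, C4a, C5–C8, C8a; cyclohexene C1′ (quaternary), C2′ (CHMe), C3′=C4′, C5′, C6′.
2. Retrosynthetic cuts, in order: O1–C8a (conjugate addition of the C2 hydroxyl to a methoxy-p-quinone), C4–C4a (Sonogashira coupling; the alkyne becomes the Z C3=C4 alkene), the side-chain CH2–CH2 bond next to C1′ (Grignard opening of an epoxide), and last the ring bond C1′–C2′.
3. Enabling feature: C2′ is allylic to the ring alkene C3′=C4′ and quaternary C1′ carries an exocyclic carbon that can be a carboxyl. The cyclohexene is therefore a γ,δ-unsaturated acid, the [3,3] product of the silyl ketene acetal of a δ-lactone whose ring oxygen sits on the future C4′ and whose (E)-but-2-en-2-yl group supplies C3′ and C2′.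
4. Forward order: tiglic aldehyde → (S)-dienol → methacrylate → RCM lactone → saturated lactone → Ireland–Claisen (carbocycle formed) → neopentyl iodide → Grignard + (R)-2-methylglycidol → alkynol → aryl alkyne → Z-alkene → quinone → pyran ring closed last.
5. Stereochemistry: C1′ and C2′ arise together by chirality transfer from the one carbinol center set by Brown allylation, relayed through an enforced boat transition state and the E alkene. C2 comes from (R)-2-methylglycidol, and its C–O bond is never broken.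

Key step: step 5

Remark: lactone 6 is carried as a mixture of C3 epimers because C3 becomes trigonal in step 5; the descriptors of the cyclohexene centers differ between 9–14 and 16–26 only through CIP priorities, not through any change in space.

Step 1
Reactants: 1 (2E)-2-methylbut-2-enal (tiglic aldehyde)
Product: 3 (4S,5E)-5-methylhepta-1,5-dien-4-ol, via borinate ester 2 (not isolated)
Conditions: (−)-Ipc2B(allyl) (1 M in pentane), Et2O, −78 °C; then NaOH, H2O2, 0 °C → rt
Reagents that add atoms: (−)-B-allyldiisopinocampheylborane, C=CCB([C@@H]1C[C@@H]2C[C@H]([C@H]1C)C2(C)C)[C@@H]1C[C@@H]2C[C@H]([C@H]1C)C2(C)C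
Why: Brown allylboration through a closed chair transition state, in which the isopinocampheyl groups from (+)-α-pinene should direct the allyl group to the Si face of the enal and so set C4 as S; oxidative work-up cleaves the borinate.

Step 2
Reactants: 3 (4S,5E)-5-methylhepta-1,5-dien-4-ol
Product: 4 (4S,5E)-5-methylhepta-1,5-dien-4-yl 2-methylprop-2-enoate
Conditions: methacryloyl chloride, Et3N, DMAP (cat.), CH2Cl2, 0 °C → rt
Reagents that add atoms: methacryloyl chloride, CC(=C)C(Cl)=O
Why: DMAP-catalysed O-acylation of the secondary allylic alcohol, which leaves the stereocenter untouched and installs the future C1′, its methyl group and the carboxyl carbon.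

Step 3
Reactants: 4 (4S,5E)-5-methylhepta-1,5-dien-4-yl 2-methylprop-2-enoate
Product: 5 (6S)-6-[(2E)-but-2-en-2-yl]-3-methyl-5,6-dihydro-2H-pyran-2-one
Conditions: second-generation Grubbs catalyst RuCl2(=CHPh)(PCy3)(H2IMes) (5 mol %), toluene, 80 °C
Reagents that add atoms: none
Why: Ring-closing metathesis joins the terminal vinyl group and the methacrylate alkene to the six-membered unsaturated lactone, the trisubstituted butenyl alkene being too hindered to take part.

Step 4
Reactants: 5 (6S)-6-[(2E)-but-2-en-2-yl]-3-methyl-5,6-dihydro-2H-pyran-2-one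
Product: 6 (6S)-6-[(2E)-but-2-en-2-yl]-3-methyloxan-2-one (mixture of C3 epimers)
Conditions: Cu(OAc)2·H2O (cat.), 1,2-bis(diphenylphosphino)benzene (cat.), (EtO)2MeSiH, t-BuOH, toluene, rt
Reagents that add atoms: none
Why: CuH-catalysed conjugate reduction is selective for the enoate alkene over the isolated trisubstituted alkene and the lactone carbonyl; the new C3 center forms without control, which is harmless because it becomes trigonal in step 5.

Step 5
Reactants: 6 (6S)-6-[(2E)-but-2-en-2-yl]-3-methyloxan-2-one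
Product: 10 (1R,2S)-1,2,3-trimethylcyclohex-3-ene-1-carboxylic acid, via lithium enolate 7 (not isolated), via cyclic silyl ketene acetal 8 (not isolated), via silyl ester 9 (not isolated)
Conditions: LiN(i-Pr)2, THF, −78 °C; t-BuMe2SiCl, DMPU, −78 °C → rt; toluene, 110 °C; then 1 M HCl, THF, rt
Reagents that add atoms: lithium diisopropylamide, [Li+].CC(C)[N-]C(C)C; tert-butyldimethylsilyl chloride, CC(C)(C)[Si](C)(C)Cl (found only in intermediates 7 to 9)
Why: Deprotonation and O-silylation give ketene acetal 8, in which the endocyclic C2=C3 bond, O1 and the 6-butenyl group form an allyl vinyl ether, and a [3,3]-sigmatropic shift (Ireland–Claisen rearrangement of a lactone silyl ketene acetal, a known lactone-to-carbocycle reaction type) joins lactone C3 to the butenyl terminus, which is the C1′–C2′ bond, while the C6–O1 bond breaks. The cyclohexene closes inside a bicyclo[2.2.2]octane-like array, because the two-carbon bridge C4–C5 links positions 1 and 4 of the pericyclic array, so only a boat transition state is possible and the new ring alkene C3′=C4′ is necessarily cis. The ring-locked ketene acetal geometry and the E geometry of the butenyl group together fix the relative configuration, putting the C2′ methyl cis to the carboxyl and trans to the C1′ methyl. The absolute configuration of both new centers, quaternary C1′ and tertiary C2′, is transferred suprafacially from the single carbinol center C6 (S), which is consumed as it becomes sp2 C4′. The selectivities needed, chair against boat and E against Z ketene acetal, are removed as variables by the lactone ring, and both C3 epimers of 6 converge on one enolate. Mild acid then cleaves silyl ester 9 to acid 10, which can be purified by acid–base extraction.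

Step 6
Reactants: 10 (1R,2S)-1,2,3-trimethylcyclohex-3-ene-1-carboxylic acid
Product: 11 [(1R,2S)-1,2,3-trimethylcyclohex-3-en-1-yl]methanol
Conditions: LiAlH4, THF, 0 °C → reflux; then H2O, aq. NaOH
Reagents that add atoms: none
Why: LiAlH4 reduction of the carboxylic acid to the neopentyl primary alcohol; no stereocenter is involved.

Step 7
Reactants: 11 [(1R,2S)-1,2,3-trimethylcyclohex-3-en-1-yl]methanol
Product: 12 (5R,6S)-5-(iodomethyl)-1,5,6-trimethylcyclohex-1-ene
Conditions: PPh3, iodine, imidazole, toluene, 80 °C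
Reagents that add atoms: iodine, [I][I]
Why: Appel-type iodination by SN2 displacement of an alkoxyphosphonium ion, which at this neopentyl carbon should need heating but proceed without skeletal rearrangement.

Step 8
Reactants: 12 (5R,6S)-5-(iodomethyl)-1,5,6-trimethylcyclohex-1-ene; 13 (R)-2-methylglycidol, [(2R)-2-methyloxiran-2-yl]methanol
Product: 16 (2S)-2-methyl-4-[(1S,2R)-1,2,3-trimethylcyclohex-3-en-1-yl]butane-1,2-diol, via Grignard reagent 14 (not isolated), via chloromagnesium alkoxide 15 (not isolated)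
Conditions: 12, Mg, THF, 45 °C; separately 13, i-PrMgCl, THF, −78 °C; combine, CuI (10 mol %), THF, −40 → 0 °C; aq. NH4Cl
Reagents that add atoms: magnesium, [Mg]; isopropylmagnesium chloride, CC(C)[Mg]Cl (found only in intermediates 14 and 15)
Why: Magnesium insertion gives Grignard reagent 14, and CuI-catalysed SN2 opening of the alkoxide-masked 2,2-disubstituted epoxide at its CH2 terminus joins the fragments; the tertiary carbinol center is taken intact from 13, its descriptor becoming S only by the change of CIP priorities.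

Step 9
Reactants: 16 (2S)-2-methyl-4-[(1S,2R)-1,2,3-trimethylcyclohex-3-en-1-yl]butane-1,2-diol
Product: 18 (3S)-3-methyl-5-[(1S,2R)-1,2,3-trimethylcyclohex-3-en-1-yl]pent-1-yn-3-ol, via hydroxy aldehyde 17 (not isolated)
Conditions: IBX, EtOAc, 75 °C; filter, concentrate; then dimethyl (1-diazo-2-oxopropyl)phosphonate, K2CO3, MeOH, 0 °C → rt
Reagents that add atoms: dimethyl (1-diazo-2-oxopropyl)phosphonate (Ohira–Bestmann reagent), CC(=O)C(=[N+]=[N-])P(=O)(OC)OC
Why: IBX oxidises the primary hydroxyl of the 1,2-diol without glycol cleavage, and Seyferth–Gilbert homologation with the Ohira–Bestmann reagent converts the non-enolisable α-hydroxy aldehyde 17 into the terminal alkyne with the carbinol center unchanged.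

Step 10
Reactants: 19 2-bromo-6-methoxyphenol
Product: 20 2-bromo-6-methoxyphenyl acetate
Conditions: Ac2O, pyridine, CH2Cl2, rt
Reagents that add atoms: acetic anhydride, CC(=O)OC(C)=O
Why: Acetylation of the phenol, so that the later 2-alkynylphenol cannot cyclise to a benzofuran under the coupling conditions.

Step 11
Reactants: 18 (3S)-3-methyl-5-[(1S,2R)-1,2,3-trimethylcyclohex-3-en-1-yl]pent-1-yn-3-ol; 20 2-bromo-6-methoxyphenyl acetate
Product: 21 2-{(3S)-3-hydroxy-3-methyl-5-[(1S,2R)-1,2,3-trimethylcyclohex-3-en-1-yl]pent-1-yn-1-yl}-6-methoxyphenyl acetate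
Conditions: Pd(PhCN)2Cl2 (3 mol %), P(t-Bu)3 (6 mol %), CuI (3 mol %), i-Pr2NH, dioxane, rt → 40 °C
Reagents that add atoms: none
Why: Sonogashira coupling, with the bulky electron-rich phosphine allowing oxidative addition of the electron-rich ortho-substituted aryl bromide near room temperature; the tertiary propargylic alcohol needs no protection.

Step 12
Reactants: 21 2-{(3S)-3-hydroxy-3-methyl-5-[(1S,2R)-1,2,3-trimethylcyclohex-3-en-1-yl]pent-1-yn-1-yl}-6-methoxyphenyl acetate
Product: 22 2-{(1Z,3S)-3-hydroxy-3-methyl-5-[(1S,2R)-1,2,3-trimethylcyclohex-3-en-1-yl]pent-1-en-1-yl}-6-methoxyphenyl acetate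
Conditions: H2 (1 atm), Lindlar catalyst (Pd on CaCO3 poisoned with Pb(OAc)2), quinoline, EtOAc, rt
Reagents that add atoms: none
Why: Lindlar semi-hydrogenation delivers H2 syn to the alkyne and should stop at the Z alkene, the hindered trisubstituted ring alkene being inert to the poisoned catalyst.

Step 13
Reactants: 22 2-{(1Z,3S)-3-hydroxy-3-methyl-5-[(1S,2R)-1,2,3-trimethylcyclohex-3-en-1-yl]pent-1-en-1-yl}-6-methoxyphenyl acetate
Product: 24 2-{(1Z,3S)-3-hydroxy-3-methyl-5-[(1S,2R)-1,2,3-trimethylcyclohex-3-en-1-yl]pent-1-en-1-yl}-6-methoxycyclohexa-2,5-diene-1,4-dione, via free phenol 23 (not isolated)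
Conditions: K2CO3, MeOH, 0 °C; then (KSO3)2NO, KH2PO4, H2O/acetone, 0 °C → rt
Reagents that add atoms: potassium nitrosodisulfonate (Fremy's salt), [K+].[K+].[O-]S(=O)(=O)N([O])S(=O)(=O)[O-]
Why: Base-catalysed methanolysis of the aryl acetate frees phenol 23, and Teuber oxidation with Fremy's salt converts this 2,6-disubstituted phenol with a free para position into the p-quinone under near-neutral conditions that should not ionise the tertiary allylic alcohol.

Step 14
Reactants: 24 2-{(1Z,3S)-3-hydroxy-3-methyl-5-[(1S,2R)-1,2,3-trimethylcyclohex-3-en-1-yl]pent-1-en-1-yl}-6-methoxycyclohexa-2,5-diene-1,4-dione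
Product: 26 (2S)-6-methoxy-2-methyl-2-{2-[(1S,2R)-1,2,3-trimethylcyclohex-3-en-1-yl]ethyl}-2H-chromene-5,8-dione, via chromene hydroquinone 25 (not isolated)
Conditions: Ag2O, Et3N (10 mol %), CH2Cl2, rt, dark
Reagents that add atoms: none
Why: Intramolecular 6-endo oxa-Michael addition of the tertiary hydroxyl to the quinone carbon next to the alkenyl group (the position where 2-methoxy-1,4-benzoquinones accept oxygen nucleophiles, para to the methoxy-bearing carbon) gives hydroquinone 25, which Ag2O dehydrogenates to the quinone; the C2–O bond is never broken, so C2 stays S.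

**Compound list**

1 | (2E)-2-methylbut-2-enal (tiglic aldehyde) | C/C=C(\C)C=O | starting material
2 | (4S,5E)-5-methylhepta-1,5-dien-4-yl diisopinocampheylborinate (Ipc groups from (+)-α-pinene) | C/C=C(\C)[C@H](CC=C)OB([C@@H]1C[C@@H]2C[C@H]([C@H]1C)C2(C)C)[C@@H]1C[C@@H]2C[C@H]([C@H]1C)C2(C)C | intermediate
3 | (4S,5E)-5-methylhepta-1,5-dien-4-ol | C/C=C(\C)[C@@H](O)CC=C | intermediate
4 | (4S,5E)-5-methylhepta-1,5-dien-4-yl 2-methylprop-2-enoate | C/C=C(\C)[C@H](CC=C)OC(=O)C(C)=C | intermediate
5 | (6S)-6-[(2E)-but-2-en-2-yl]-3-methyl-5,6-dihydro-2H-pyran-2-one | C/C=C(\C)[C@@H]1CC=C(C)C(=O)O1 | intermediate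
6 | (6S)-6-[(2E)-but-2-en-2-yl]-3-methyloxan-2-one (C3 epimers) | C/C=C(\C)[C@@H]1CCC(C)C(=O)O1 | intermediate
7 | lithium enolate of 6, lithium (2S)-2-[(2E)-but-2-en-2-yl]-5-methyl-3,4-dihydro-2H-pyran-6-olate | C/C=C(\C)[C@@H]1CCC(C)=C(O[Li])O1 | intermediate
8 | tert-butyl{[(2S)-2-[(2E)-but-2-en-2-yl]-5-methyl-3,4-dihydro-2H-pyran-6-yl]oxy}dimethylsilane | C/C=C(\C)[C@@H]1CCC(C)=C(O[Si](C)(C)C(C)(C)C)O1 | intermediate
9 | tert-butyldimethylsilyl (1R,2S)-1,2,3-trimethylcyclohex-3-ene-1-carboxylate | CC(C)(C)[Si](C)(C)OC(=O)[C@]1(C)CCC=C(C)[C@@H]1C | intermediate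
10 | (1R,2S)-1,2,3-trimethylcyclohex-3-ene-1-carboxylic acid | OC(=O)[C@]1(C)CCC=C(C)[C@@H]1C | intermediate
11 | [(1R,2S)-1,2,3-trimethylcyclohex-3-en-1-yl]methanol | OC[C@]1(C)CCC=C(C)[C@@H]1C | intermediate
12 | (5R,6S)-5-(iodomethyl)-1,5,6-trimethylcyclohex-1-ene | IC[C@]1(C)CCC=C(C)[C@@H]1C | intermediate
13 | (R)-2-methylglycidol, [(2R)-2-methyloxiran-2-yl]methanol | OC[C@]1(C)CO1 | starting material
14 | {[(1R,2S)-1,2,3-trimethylcyclohex-3-en-1-yl]methyl}magnesium iodide | I[Mg]C[C@]1(C)CCC=C(C)[C@@H]1C | intermediate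
15 | chloromagnesium alkoxide of 13, chloro{[(2S)-2-methyloxiran-2-yl]methoxy}magnesium (same arrangement in space as 13) | Cl[Mg]OC[C@]1(C)CO1 | intermediate
16 | (2S)-2-methyl-4-[(1S,2R)-1,2,3-trimethylcyclohex-3-en-1-yl]butane-1,2-diol | OC[C@@](C)(O)CC[C@]1(C)CCC=C(C)[C@@H]1C | intermediate
17 | (2S)-2-hydroxy-2-methyl-4-[(1S,2R)-1,2,3-trimethylcyclohex-3-en-1-yl]butanal | O=C[C@@](C)(O)CC[C@]1(C)CCC=C(C)[C@@H]1C | intermediate
18 | (3S)-3-methyl-5-[(1S,2R)-1,2,3-trimethylcyclohex-3-en-1-yl]pent-1-yn-3-ol | C#C[C@@](C)(O)CC[C@]1(C)CCC=C(C)[C@@H]1C | intermediate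
19 | 2-bromo-6-methoxyphenol | COc1cccc(Br)c1O | starting material
20 | 2-bromo-6-methoxyphenyl acetate | COc1cccc(Br)c1OC(C)=O | intermediate
21 | 2-{(3S)-3-hydroxy-3-methyl-5-[(1S,2R)-1,2,3-trimethylcyclohex-3-en-1-yl]pent-1-yn-1-yl}-6-methoxyphenyl acetate | COc1cccc(C#C[C@@](C)(O)CC[C@]2(C)CCC=C(C)[C@@H]2C)c1OC(C)=O | intermediate
22 | 2-{(1Z,3S)-3-hydroxy-3-methyl-5-[(1S,2R)-1,2,3-trimethylcyclohex-3-en-1-yl]pent-1-en-1-yl}-6-methoxyphenyl acetate | COc1cccc(/C=C\[C@@](C)(O)CC[C@]2(C)CCC=C(C)[C@@H]2C)c1OC(C)=O | intermediate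
23 | 2-{(1Z,3S)-3-hydroxy-3-methyl-5-[(1S,2R)-1,2,3-trimethylcyclohex-3-en-1-yl]pent-1-en-1-yl}-6-methoxyphenol | COc1cccc(/C=C\[C@@](C)(O)CC[C@]2(C)CCC=C(C)[C@@H]2C)c1O | intermediate
24 | 2-{(1Z,3S)-3-hydroxy-3-methyl-5-[(1S,2R)-1,2,3-trimethylcyclohex-3-en-1-yl]pent-1-en-1-yl}-6-methoxycyclohexa-2,5-diene-1,4-dione | COC1=CC(=O)C=C(/C=C\[C@@](C)(O)CC[C@]2(C)CCC=C(C)[C@@H]2C)C1=O | intermediate
25 | (2S)-6-methoxy-2-methyl-2-{2-[(1S,2R)-1,2,3-trimethylcyclohex-3-en-1-yl]ethyl}-2H-chromene-5,8-diol | COc1cc(O)c2c(c1O)C=C[C@](C)(CC[C@]3(C)CCC=C(C)[C@@H]3C)O2 | intermediate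
26 | (2S)-6-methoxy-2-methyl-2-{2-[(1S,2R)-1,2,3-trimethylcyclohex-3-en-1-yl]ethyl}-2H-chromene-5,8-dione | COC1=CC(=O)C2=C(C=C[C@](C)(CC[C@]3(C)CCC=C(C)[C@@H]3C)O2)C1=O | target

Total steps: 14. Longest linear sequence: 13 (steps 1–9 and 11–14; step 10 prepares the aryl partner).

**Three steps most likely to fail**

Step 14 (pyran closure). The conjugate addition of the hindered tertiary hydroxyl may be slower than the decomposition of the alkenylquinone (oligomerisation through the vinylquinone, or ionisation of the allylic alcohol), and reoxidation may lag behind. The fallback sets out from alkynol 18 and comes back at target 26. The potassium alkoxide of 18 (KN(SiMe3)2, THF/DMF, 0 °C) displaces fluoride from 4-fluoro-3-nitroanisole by SNAr, with retention because only the aryl C–F bond breaks, to give nitroaryl propargyl ether F1. Ph3PAuNTf2 (cat., CH2Cl2, rt) then effects 6-endo-dig hydroarylation at the free ortho position to give 8-nitrochromene F2, again without cleaving the C2–O bond; a thermal propargyl Claisen rearrangement is avoided because it passes through a ring-opened dienone and would endanger C2. Zn in AcOH reduces the nitro group to 8-aminochromene F3, and Teuber oxidation of this arylamine, whose para position C5 is free, with (KSO3)2NO in buffered aqueous acetone gives quinone 26.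

Step 8 (fragment union). Formation of the neopentyl-type Grignard reagent may be accompanied by reductive dimerisation or protonation, and the opening of the alkoxide-bearing epoxide may be too slow, so that the organometallic is lost. The fallback sets out from alcohol 11 and comes back at diol 16, building the tertiary carbinol by asymmetric epoxidation instead of taking it from the chiral pool. Swern oxidation of 11 gives aldehyde F4, and Wittig methylenation (Ph3P=CH2) gives vinylcyclohexene F5. 9-BBN hydroborates only the vinyl group to alkylborane F6, which undergoes B-alkyl Suzuki–Miyaura coupling with 2-bromoprop-2-en-1-ol (Pd(dppf)Cl2, aq. K3PO4) to give allylic alcohol F7. Sharpless asymmetric epoxidation with Ti(Oi-Pr)4, (+)-diethyl (2R,3R)-tartrate and t-BuOOH gives epoxy alcohol F8, and LiAlH4 opens the epoxide at its CH2 terminus, which becomes the methyl group, to give 16.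

Step 5 (key step). Deprotonation of the α-branched lactone may be incomplete, or be followed by C-silylation or ring cleavage, so that too little ketene acetal is available for the strained boat transition state. The fallback sets out from unsaturated lactone 5 and comes back at acid 10, generating the ketene acetal reductively and without base. RhCl(PPh3)3-catalysed 1,4-hydrosilylation of 5 with Et3SiH (toluene, 60 °C) should give triethylsilyl ketene acetal F9 regiospecifically; heating to 110 °C should bring about the same [3,3] shift to triethylsilyl ester F10, and aqueous acid releases 10.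

**Further compounds**

F1 | step 14 | 4-methoxy-1-({(3S)-3-methyl-5-[(1S,2R)-1,2,3-trimethylcyclohex-3-en-1-yl]pent-1-yn-3-yl}oxy)-2-nitrobenzene | COc1ccc(O[C@](C)(C#C)CC[C@]2(C)CCC=C(C)[C@@H]2C)c([N+](=O)[O-])c1
F2 | step 14 | (2S)-6-methoxy-2-methyl-8-nitro-2-{2-[(1S,2R)-1,2,3-trimethylcyclohex-3-en-1-yl]ethyl}-2H-chromene | COc1cc([N+](=O)[O-])c2c(c1)C=C[C@](C)(CC[C@]3(C)CCC=C(C)[C@@H]3C)O2
F3 | step 14 | (2S)-6-methoxy-2-methyl-2-{2-[(1S,2R)-1,2,3-trimethylcyclohex-3-en-1-yl]ethyl}-2H-chromen-8-amine | COc1cc(N)c2c(c1)C=C[C@](C)(CC[C@]3(C)CCC=C(C)[C@@H]3C)O2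
F4 | step 8 | (1R,2S)-1,2,3-trimethylcyclohex-3-ene-1-carbaldehyde | O=C[C@]1(C)CCC=C(C)[C@@H]1C
F5 | step 8 | (5S,6S)-5-ethenyl-1,5,6-trimethylcyclohex-1-ene | C=C[C@]1(C)CCC=C(C)[C@@H]1C
F6 | step 8 | 9-{2-[(1R,2R)-1,2,3-trimethylcyclohex-3-en-1-yl]ethyl}-9-borabicyclo[3.3.1]nonane | B1(CC[C@]2(C)CCC=C(C)[C@@H]2C)C2CCCC1CCC2
F7 | step 8 | 2-methylidene-4-[(1S,2R)-1,2,3-trimethylcyclohex-3-en-1-yl]butan-1-ol | OCC(=C)CC[C@]1(C)CCC=C(C)[C@@H]1C
F8 | step 8 | [(2S)-2-{2-[(1S,2R)-1,2,3-trimethylcyclohex-3-en-1-yl]ethyl}oxiran-2-yl]methanol | OC[C@@]1(CC[C@]2(C)CCC=C(C)[C@@H]2C)CO1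
F9 | step 5 | {[(2S)-2-[(2E)-but-2-en-2-yl]-5-methyl-3,4-dihydro-2H-pyran-6-yl]oxy}triethylsilane | C/C=C(\C)[C@@H]1CCC(C)=C(O[Si](CC)(CC)CC)O1
F10 | step 5 | triethylsilyl (1R,2S)-1,2,3-trimethylcyclohex-3-ene-1-carboxylate | CC[Si](CC)(CC)OC(=O)[C@]1(C)CCC=C(C)[C@@H]1C
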